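## Retrosynthetic overview

1. Endgame: the four benzyl ethers and the two ring A silyl ethers come off last. The ester at O3 is cut back to a protected (2R,3R)-2,3-cis-flavan-3-ol and 4-(benzyloxy)benzoic acid.
2. Both stereocentres come from one reduction. The racemic flavan-3-one epimerises at C2 and is reduced under dynamic kinetic resolution.
3. Structural feature used: in ring C, the unit O1–C2H(ring B)–C3(O) is a benzylic ether carbon on the ring A oxygen, next to an oxygenated carbon. If C3 is placed on ring A as a ketone ortho to O1, the C2 hydrogens sit in its delta position, and light can join C2 to C3 (Norrish–Yang).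
4. This gives a five-membered ring, a 2-aryl-3-hydroxy-2,3-dihydrobenzofuran-3-carboxylate. The ester carbon becomes C4 when the ring A carbon C3a shifts from C3 onto it, which widens the ring to the six-membered ring C.
5. Ring order: rings A and B and the benzoate ring are bought, the dihydrofuran ring forms in step 4, and ring C forms in step 7. The photosubstrate comes from phloroglucinol in three steps (C-oxalylation, twofold silylation, Mitsunobu etherification).

Key step: step 4

Assumption: the induction in step 8 follows the usual picture of the Ru–H/N–H transition state. The C4/ring A flank takes the place next to the eta6-arene and the substituted C2 flank takes the open place, with the enantiomer of the complex chosen to give 3R. Both antipodes of the complex are commercial, and a test reduction shows the sense of induction.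

## Route

Step 1
Reactants: 1 phloroglucinol; 2 methyl chlorooxoacetate
Product: 3 methyl 2-oxo-2-(2,4,6-trihydroxyphenyl)acetate
Conditions: AlCl3 (3.5 equiv), CH2Cl2/PhNO2, 0 °C to rt; ice/1 M HCl
Reagents that add atoms: none
Why: Friedel–Crafts C-acylation of a very nucleophilic arene, in which the aluminium chelate between the new ketone and an ortho phenoxide deactivates the ring, so the reaction should stop after one acyl group as in the standard preparation of acylphloroglucinols.

Step 2
Reactants: 3 methyl 2-oxo-2-(2,4,6-trihydroxyphenyl)acetate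
Product: 4 methyl 2-[2,4-bis(tert-butyldimethylsilyloxy)-6-hydroxyphenyl]-2-oxoacetate
Conditions: TBSCl (2.1 equiv), imidazole (4.5 equiv), DMF, 0 °C
Reagents that add atoms: tert-butyldimethylsilyl chloride, CC(C)(C)[Si](C)(C)Cl
Why: Imidazole-promoted silylation takes the para hydroxyl and one of the two equivalent ortho hydroxyls, while the last hydroxyl is held in a strong hydrogen bond to the ketone, the selectivity relied on for twofold protection of acylphloroglucinols.

Step 3
Reactants: 4 methyl 2-[2,4-bis(tert-butyldimethylsilyloxy)-6-hydroxyphenyl]-2-oxoacetate; 5 3,4,5-tris(benzyloxy)benzyl alcohol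
Product: 6 methyl 2-{2,4-bis(tert-butyldimethylsilyloxy)-6-[3,4,5-tris(benzyloxy)benzyloxy]phenyl}-2-oxoacetate
Conditions: PPh3, DIAD, THF, 0 °C to rt
Reagents that add atoms: none
Why: Mitsunobu etherification, in which the chelated phenol is acidic enough to protonate the phosphine–azodicarboxylate betaine and its phenoxide displaces the activated primary benzylic oxygen under neutral conditions, avoiding carbonate bases that would strip or scramble aryl silyl ethers.

Step 4
Reactants: 6 methyl 2-{2,4-bis(tert-butyldimethylsilyloxy)-6-[3,4,5-tris(benzyloxy)benzyloxy]phenyl}-2-oxoacetate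
Product: 8 methyl 4,6-bis(tert-butyldimethylsilyloxy)-3-hydroxy-2-[3,4,5-tris(benzyloxy)phenyl]-2,3-dihydrobenzofuran-3-carboxylate (racemic mixture of the C2/C3 diastereomers), via 1,5-biradical 7 (not isolated)
Conditions: hν (365 nm LEDs or medium-pressure Hg lamp through Pyrex), degassed benzene (5 mM), 20 °C
Reagents that add atoms: none
Why: Excitation of the twisted aryl alpha-keto ester gives its n,pi* triplet, whose ketone oxygen takes a hydrogen from the O–CH2 carbon in the delta position through a seven-membered transition state, and the ketyl and alpha-aryloxybenzyl radical centres of 1,5-biradical 7 then combine to form C2–C3. The closest known reaction type is the Norrish–Yang photocyclisation of o-benzyloxyphenyl ketones and o-benzyloxyphenylglyoxylates to 2-aryl-3-hydroxy-2,3-dihydrobenzofurans. The one new ring, the five-membered dihydrofuran (O1, C2, C3, C3a, C7a), closes by intramolecular radical–radical combination of the 1,5-biradical. C2 and C3 arise without control as racemic cis and trans isomers, which is harmless because C3 becomes sp2 in step 7 and C2 is equilibrated in step 8. The step needs only site selectivity of hydrogen abstraction: the other ortho substituent has silicon in the delta position and so no hydrogen there, the ester OCH3 offers only strong primary C–H bonds, and the ring B benzyl ethers lie far from the carbonyl. High dilution in a solvent without weak C–H bonds should keep bimolecular photoreduction down.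

Step 5
Reactants: 8 methyl 4,6-bis(tert-butyldimethylsilyloxy)-3-hydroxy-2-[3,4,5-tris(benzyloxy)phenyl]-2,3-dihydrobenzofuran-3-carboxylate
Product: 9 4,6-bis(tert-butyldimethylsilyloxy)-3-(hydroxymethyl)-2-[3,4,5-tris(benzyloxy)phenyl]-2,3-dihydrobenzofuran-3-ol (racemic diastereomers)
Conditions: LiBH4 (2 equiv), THF, 0 °C to rt; then water
Reagents that add atoms: none
Why: Chemoselective ester reduction by LiBH4, helped by lithium coordination to the neighbouring alkoxide, in which aryl silyl and benzyl ethers are inert and no acid is present that could dehydrate the tertiary benzylic alcohol.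

Step 6
Reactants: 9 4,6-bis(tert-butyldimethylsilyloxy)-3-(hydroxymethyl)-2-[3,4,5-tris(benzyloxy)phenyl]-2,3-dihydrobenzofuran-3-ol
Product: 10 {4,6-bis(tert-butyldimethylsilyloxy)-3-hydroxy-2-[3,4,5-tris(benzyloxy)phenyl]-2,3-dihydrobenzofuran-3-yl}methyl methanesulfonate (racemic diastereomers)
Conditions: MsCl (1.1 equiv), Et3N, CH2Cl2, −30 °C to 0 °C
Reagents that add atoms: methanesulfonyl chloride, CS(=O)(=O)Cl
Why: Selective sulfonylation of the primary hydroxyl, since the tertiary and doubly flanked C3 hydroxyl does not react with MsCl/Et3N at low temperature.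

Step 7
Reactants: 10 {4,6-bis(tert-butyldimethylsilyloxy)-3-hydroxy-2-[3,4,5-tris(benzyloxy)phenyl]-2,3-dihydrobenzofuran-3-yl}methyl methanesulfonate
Product: 11 rac-5,7-bis(tert-butyldimethylsilyloxy)-2-[3,4,5-tris(benzyloxy)phenyl]chroman-3-one
Conditions: LiClO4 (3 equiv), 2,6-lutidine (2 equiv), THF, 50 °C, argon
Reagents that add atoms: none
Why: Proposed new method: the hydroxyl stays un-ionised because the hindered pyridine only takes up the acid, so three-membered ring closure by oxygen should be slow, whereas the 2,4,6-trioxygenated ring A lies next to the out-of-plane C3–CH2 bond and can displace the lithium-activated mesylate through an aryl-bridged transition state whose charge rests on the three oxygen-bearing carbons; collapse with the lone pair of the C3 oxygen breaks C3–C3a and gives the six-membered 3-ketone with the former ester carbon as C4; the aryl shift should outrun the shift of C2 (which would lead to the 4-ketone) because only the arene offers pi participation; the closest known reaction types are the LiClO4/CaCO3 pinacol-type ring expansion of diol monosulfonates, the organoaluminium-promoted aryl shift of 2-mesyloxy alcohols and the Tiffeneau–Demjanov homologation of benzo-fused cyclic ketones; no stereocentre is set and C2 stays racemic.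

Step 8
Reactants: 11 rac-5,7-bis(tert-butyldimethylsilyloxy)-2-[3,4,5-tris(benzyloxy)phenyl]chroman-3-one
Product: 13 (2R,3R)-5,7-bis(tert-butyldimethylsilyloxy)-2-[3,4,5-tris(benzyloxy)phenyl]chroman-3-ol, via achiral enol 12 (not isolated)
Conditions: RuCl(p-cymene)(TsDPEN) (3 mol %, whichever enantiomer leads to the (2R,3R)-alcohol), HCO2H/Et3N (1:1), EtOAc, 40 °C, argon
Reagents that add atoms: none
Why: Proposed new method: the C2–H of 11 is flanked by the ketone, ring B and O1, so triethylamine should interconvert the two enantiomers through enol 12 faster than either is reduced, while the chosen enantiomer of the Ru–H/N–H species delivers hydride to C3 from the ring face away from ring B (hence 2,3-cis) and, with the substituted C2 flank turned away from the eta6-arene, should prefer the Si face of the (2R)-ketone, which sets C3 as R and fixes C2 as R; Noyori–Ikariya transfer hydrogenation with dynamic kinetic resolution is established for 3-arylchroman-4-ones, 2-substituted indanones and tetralones and alpha-substituted beta-keto esters, but not for a non-conjugated 2-arylchroman-3-one.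

Step 9
Reactants: 13 (2R,3R)-5,7-bis(tert-butyldimethylsilyloxy)-2-[3,4,5-tris(benzyloxy)phenyl]chroman-3-ol; 14 4-(benzyloxy)benzoic acid
Product: 16 (2R,3R)-5,7-bis(tert-butyldimethylsilyloxy)-2-[3,4,5-tris(benzyloxy)phenyl]chroman-3-yl 4-(benzyloxy)benzoate, via O-acylisourea 15 (not isolated)
Conditions: DCC (1.5 equiv), DMAP (0.2 equiv), CH2Cl2, 0 °C to rt
Reagents that add atoms: none
Why: Steglich esterification, in which DMAP carries the acyl group from O-acylisourea 15 to the axial C3 hydroxyl without breaking any bond to a stereocentre, as is routine for 3-O-acyl derivatives of protected 2,3-cis-flavan-3-ols.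

Step 10
Reactants: 16 (2R,3R)-5,7-bis(tert-butyldimethylsilyloxy)-2-[3,4,5-tris(benzyloxy)phenyl]chroman-3-yl 4-(benzyloxy)benzoate
Product: 17 (2R,3R)-5,7-dihydroxy-2-[3,4,5-tris(benzyloxy)phenyl]chroman-3-yl 4-(benzyloxy)benzoate
Conditions: TBAF (2.2 equiv), AcOH (2.5 equiv), THF, 0 °C
Reagents that add atoms: none
Why: Fluoride cleavage of the two aryl silyl ethers, with acetic acid buffering the phenoxides so that the benzoate is neither cleaved nor moved and C2 is not epimerised.

Step 11
Reactants: 17 (2R,3R)-5,7-dihydroxy-2-[3,4,5-tris(benzyloxy)phenyl]chroman-3-yl 4-(benzyloxy)benzoate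
Product: 18 epigallocatechin 3-O-(4-hydroxybenzoate), (2R,3R)
Conditions: H2 (1 atm), Pd(OH)2/C, THF/MeOH, rt
Reagents that add atoms: none
Why: Neutral hydrogenolysis of the four O-benzyl groups, the standard last step for catechin esters, in which the cyclic O1–C2 ether, the ester and both stereocentres are known to survive and only filtration and evaporation are needed.

## Compound list

1 | phloroglucinol | Oc1cc(O)cc(O)c1 | starting material
2 | methyl chlorooxoacetate | COC(=O)C(Cl)=O | starting material
3 | methyl 2-oxo-2-(2,4,6-trihydroxyphenyl)acetate | COC(=O)C(=O)c1c(O)cc(O)cc1O | intermediate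
4 | methyl 2-[2,4-bis(tert-butyldimethylsilyloxy)-6-hydroxyphenyl]-2-oxoacetate | COC(=O)C(=O)c1c(O)cc(O[Si](C)(C)C(C)(C)C)cc1O[Si](C)(C)C(C)(C)C | intermediate
5 | 3,4,5-tris(benzyloxy)benzyl alcohol | OCc1cc(OCc2ccccc2)c(OCc2ccccc2)c(OCc2ccccc2)c1 | starting material
6 | methyl 2-{2,4-bis(tert-butyldimethylsilyloxy)-6-[3,4,5-tris(benzyloxy)benzyloxy]phenyl}-2-oxoacetate | COC(=O)C(=O)c1c(O[Si](C)(C)C(C)(C)C)cc(O[Si](C)(C)C(C)(C)C)cc1OCc1cc(OCc2ccccc2)c(OCc2ccccc2)c(OCc2ccccc2)c1 | intermediate
7 | 1,5-biradical (ketyl carbon and alpha-aryloxybenzyl carbon), not isolated | COC(=O)[C](O)c1c(O[Si](C)(C)C(C)(C)C)cc(O[Si](C)(C)C(C)(C)C)cc1O[CH]c1cc(OCc2ccccc2)c(OCc2ccccc2)c(OCc2ccccc2)c1 | intermediate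
8 | methyl 4,6-bis(tert-butyldimethylsilyloxy)-3-hydroxy-2-[3,4,5-tris(benzyloxy)phenyl]-2,3-dihydrobenzofuran-3-carboxylate (racemic diastereomers) | COC(=O)C1(O)C(c2cc(OCc3ccccc3)c(OCc3ccccc3)c(OCc3ccccc3)c2)Oc2cc(O[Si](C)(C)C(C)(C)C)cc(O[Si](C)(C)C(C)(C)C)c21 | intermediate
9 | 4,6-bis(tert-butyldimethylsilyloxy)-3-(hydroxymethyl)-2-[3,4,5-tris(benzyloxy)phenyl]-2,3-dihydrobenzofuran-3-ol (racemic diastereomers) | OCC1(O)C(c2cc(OCc3ccccc3)c(OCc3ccccc3)c(OCc3ccccc3)c2)Oc2cc(O[Si](C)(C)C(C)(C)C)cc(O[Si](C)(C)C(C)(C)C)c21 | intermediate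
10 | {4,6-bis(tert-butyldimethylsilyloxy)-3-hydroxy-2-[3,4,5-tris(benzyloxy)phenyl]-2,3-dihydrobenzofuran-3-yl}methyl methanesulfonate (racemic diastereomers) | CS(=O)(=O)OCC1(O)C(c2cc(OCc3ccccc3)c(OCc3ccccc3)c(OCc3ccccc3)c2)Oc2cc(O[Si](C)(C)C(C)(C)C)cc(O[Si](C)(C)C(C)(C)C)c21 | intermediate
11 | rac-5,7-bis(tert-butyldimethylsilyloxy)-2-[3,4,5-tris(benzyloxy)phenyl]chroman-3-one | O=C1Cc2c(O[Si](C)(C)C(C)(C)C)cc(O[Si](C)(C)C(C)(C)C)cc2OC1c1cc(OCc2ccccc2)c(OCc2ccccc2)c(OCc2ccccc2)c1 | intermediate
12 | 5,7-bis(tert-butyldimethylsilyloxy)-2-[3,4,5-tris(benzyloxy)phenyl]-4H-chromen-3-ol (achiral enol), not isolated | OC1=C(c2cc(OCc3ccccc3)c(OCc3ccccc3)c(OCc3ccccc3)c2)Oc2cc(O[Si](C)(C)C(C)(C)C)cc(O[Si](C)(C)C(C)(C)C)c2C1 | intermediate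
13 | (2R,3R)-5,7-bis(tert-butyldimethylsilyloxy)-2-[3,4,5-tris(benzyloxy)phenyl]chroman-3-ol | O[C@@H]1Cc2c(O[Si](C)(C)C(C)(C)C)cc(O[Si](C)(C)C(C)(C)C)cc2O[C@@H]1c1cc(OCc2ccccc2)c(OCc2ccccc2)c(OCc2ccccc2)c1 | intermediate
14 | 4-(benzyloxy)benzoic acid | OC(=O)c1ccc(OCc2ccccc2)cc1 | starting material
15 | N,N'-dicyclohexyl-O-[4-(benzyloxy)benzoyl]isourea, not isolated | O=C(OC(=NC1CCCCC1)NC1CCCCC1)c1ccc(OCc2ccccc2)cc1 | intermediate
16 | (2R,3R)-5,7-bis(tert-butyldimethylsilyloxy)-2-[3,4,5-tris(benzyloxy)phenyl]chroman-3-yl 4-(benzyloxy)benzoate | O=C(O[C@@H]1Cc2c(O[Si](C)(C)C(C)(C)C)cc(O[Si](C)(C)C(C)(C)C)cc2O[C@@H]1c1cc(OCc2ccccc2)c(OCc2ccccc2)c(OCc2ccccc2)c1)c1ccc(OCc2ccccc2)cc1 | intermediate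
17 | (2R,3R)-5,7-dihydroxy-2-[3,4,5-tris(benzyloxy)phenyl]chroman-3-yl 4-(benzyloxy)benzoate | O=C(O[C@@H]1Cc2c(O)cc(O)cc2O[C@@H]1c1cc(OCc2ccccc2)c(OCc2ccccc2)c(OCc2ccccc2)c1)c1ccc(OCc2ccccc2)cc1 | intermediate
18 | epigallocatechin 3-O-(4-hydroxybenzoate), (2R,3R) | O=C(O[C@@H]1Cc2c(O)cc(O)cc2O[C@@H]1c1cc(O)c(O)c(O)c1)c1ccc(O)cc1 | target

Total step count: 11
Longest linear sequence: 11 steps (1 to 18)

## Steps most likely to fail

**Step 7 (aryl-shift ring expansion).**
- What may go wrong:
  - The C3 hydroxyl may close onto the CH2 to give a spiro-epoxide, which cannot give the ring-expanded ketone.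
  - The tertiary, very electron-rich benzylic C3–O bond may ionise, with loss of the C2 hydrogen and aromatisation of the five-membered ring.
  - C2 may migrate in place of the ring A carbon.
- Fallback, from 8 back to 11:
  - Aminolysis of the ester with the aluminium amide from Me3Al and NH4Cl (toluene, 50 °C) should give the primary carboxamide F1.
  - Reduction with BH3·THF should give the 3-(aminomethyl)-2,3-dihydrobenzofuran-3-ol F2.
  - Diazotisation (NaNO2, AcOH/H2O/THF, 0 °C) starts a Tiffeneau–Demjanov ring expansion to 11.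
  - Dinitrogen leaves without assistance. The preference for aryl migration is known for the 1-(aminomethyl) carbinols of benzo-fused cyclic ketones.
  - The step count does not change.

**Step 8 (dynamic kinetic transfer hydrogenation).**
- What may go wrong:
  - The catalyst may discriminate poorly between the two benzylic flanks of a non-conjugated ketone.
  - Epimerisation at C2 may be too slow relative to reduction, so the process becomes a plain kinetic resolution.
  - Traces of air may oxidise the enol.
  - The aryl silyl ethers may be slowly lost in the amine-rich medium.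
- Fallback, from 11 back to 13:
  - L-Selectride (THF, −78 °C) attacks from the face away from ring B, as is known for protected flavan-3-ones, and should give the racemic 2,3-cis-flavan-3-ol F3.
  - Steglich esterification with (S)-O-methylmandelic acid gives the (2R,3R)-configured ester F4 and the (2S,3S)-configured ester F5.
  - The two esters are separated by chromatography or crystallisation.
  - LiBH4 (THF, 0 °C) cleaves F4 reductively to 13.

**Step 4 (Norrish–Yang photocyclisation).**
- What may go wrong:
  - A low-lying pi,pi* or charge-transfer triplet of the trioxygenated aryl ketone may slow hydrogen abstraction.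
  - Back transfer of hydrogen in the biradical may lower the efficiency.
  - The excited ketone may take a hydrogen from the ester methyl group and cleave the ester, or undergo bimolecular photoreduction.
- Fallback, from 4 and 5 back to 8, which makes the same two ring bonds by polar chemistry:
  - Alcohol 5 with tetrahydrothiophene and HBF4·OEt2 should give the benzylic sulfonium salt F6.
  - LiHMDS (2.1 equiv, THF, −78 °C to rt) deprotonates phenol 4 and forms the ylide.
  - The ylide adds to the activated ketone of 4 in a Corey–Chaykovsky reaction to give the glycidic ester F7.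
  - The ortho phenoxide opens F7 at the ring B benzylic carbon to give 8.

## Further compounds

F1 | step 7 | 4,6-bis(tert-butyldimethylsilyloxy)-3-hydroxy-2-[3,4,5-tris(benzyloxy)phenyl]-2,3-dihydrobenzofuran-3-carboxamide (racemic diastereomers) | NC(=O)C1(O)C(c2cc(OCc3ccccc3)c(OCc3ccccc3)c(OCc3ccccc3)c2)Oc2cc(O[Si](C)(C)C(C)(C)C)cc(O[Si](C)(C)C(C)(C)C)c21
F2 | step 7 | 3-(aminomethyl)-4,6-bis(tert-butyldimethylsilyloxy)-2-[3,4,5-tris(benzyloxy)phenyl]-2,3-dihydrobenzofuran-3-ol (racemic diastereomers) | NCC1(O)C(c2cc(OCc3ccccc3)c(OCc3ccccc3)c(OCc3ccccc3)c2)Oc2cc(O[Si](C)(C)C(C)(C)C)cc(O[Si](C)(C)C(C)(C)C)c21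
F3 | step 8 | rac-2,3-cis-5,7-bis(tert-butyldimethylsilyloxy)-2-[3,4,5-tris(benzyloxy)phenyl]chroman-3-ol (both enantiomers written) | O[C@@H]1Cc2c(O[Si](C)(C)C(C)(C)C)cc(O[Si](C)(C)C(C)(C)C)cc2O[C@@H]1c1cc(OCc2ccccc2)c(OCc2ccccc2)c(OCc2ccccc2)c1.O[C@H]1Cc2c(O[Si](C)(C)C(C)(C)C)cc(O[Si](C)(C)C(C)(C)C)cc2O[C@H]1c1cc(OCc2ccccc2)c(OCc2ccccc2)c(OCc2ccccc2)c1
F4 | step 8 | (2R,3R)-5,7-bis(tert-butyldimethylsilyloxy)-2-[3,4,5-tris(benzyloxy)phenyl]chroman-3-yl (S)-2-methoxy-2-phenylacetate | CO[C@H](C(=O)O[C@@H]1Cc2c(O[Si](C)(C)C(C)(C)C)cc(O[Si](C)(C)C(C)(C)C)cc2O[C@@H]1c1cc(OCc2ccccc2)c(OCc2ccccc2)c(OCc2ccccc2)c1)c1ccccc1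
F5 | step 8 | (2S,3S)-5,7-bis(tert-butyldimethylsilyloxy)-2-[3,4,5-tris(benzyloxy)phenyl]chroman-3-yl (S)-2-methoxy-2-phenylacetate | CO[C@H](C(=O)O[C@H]1Cc2c(O[Si](C)(C)C(C)(C)C)cc(O[Si](C)(C)C(C)(C)C)cc2O[C@H]1c1cc(OCc2ccccc2)c(OCc2ccccc2)c(OCc2ccccc2)c1)c1ccccc1
F6 | step 4 | 1-[3,4,5-tris(benzyloxy)benzyl]tetrahydrothiophenium tetrafluoroborate | F[B-](F)(F)F.C1CC[S+](C1)Cc1cc(OCc2ccccc2)c(OCc2ccccc2)c(OCc2ccccc2)c1
F7 | step 4 | methyl 2-[2,4-bis(tert-butyldimethylsilyloxy)-6-hydroxyphenyl]-3-[3,4,5-tris(benzyloxy)phenyl]oxirane-2-carboxylate (racemic) | COC(=O)C1(OC1c1cc(OCc2ccccc2)c(OCc2ccccc2)c(OCc2ccccc2)c1)c1c(O)cc(O[Si](C)(C)C(C)(C)C)cc1O[Si](C)(C)C(C)(C)C
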